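**Retrosynthetic overview**
1. Target ⇐ C2 carbinol oxidised last; oxirane closed from a tertiary/primary diol monotosylate; the three esters put on one at a time (acetate after an enzymatic ketone reduction, C6 ester by tin-directed equatorial acylation, C5 ester by Yamaguchi coupling).
2. Cyclopentane ring (second ring) ⇐ intramolecular aldol condensation of a C7a-acetonyl/C3a-acetaldehyde pair to a 1-acetylcyclopentene, then epoxidation/SmI2 to the β-hydroxy ketone; side-chain carbinol by a ketoreductase.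
3. trans C3a/C7a arms ⇐ cuprate conjugate allylation and enolate alkylation of a cyclohexenone; C4 methylidene by Tebbe olefination; C5/C6 cis-diol by OsO4 anti to the C7 substituent.
4. Cyclohexenone (first ring) ⇐ amine-catalysed Michael addition of an aldehyde to methyl vinyl ketone plus aldol condensation; the aldehyde's quaternary carbinol ⇐ Sharpless epoxidation of methallyl alcohol (first stereocentre).
5. Acids ⇐ Ru/H8-BINAP hydrogenation of tiglic acid and syn-carbocupration of ethyl but-2-ynoate. Ring order: cyclohexane, then cyclopentane, then oxirane.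

Convention: locants C1–C7a are those of the hydrindane core of the target (C1 carries the acetoxyethyl group, C2 is the ketone carbon, C4 the methylidene-bearing carbon, C5 and C6 the ester-bearing carbons, C7 the oxirane-bearing carbon). C11 is the carbinol carbon on C1, C13 the quaternary carbon on C7, C14 its CH2–O carbon. The same locants are used for monocyclic precursors.
Assumption: the configuration at C2 in 27–38 (an epoxide/carbinol carbon that becomes the ketone in the last step) is left unassigned; the major epimer is carried on.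
Note: 12 is expected in about 92–95% ee; the minor enantiomer becomes a diastereomer of 15 and is removed by chromatography there.

Step 1
Reactants: 1 tiglic acid
Product: 2 (S)-2-methylbutanoic acid
Conditions: H2 (4 atm), Ru(OAc)2[(S)-H8-BINAP] (0.5 mol%), MeOH, 20 °C
Reagents that add atoms: none
Why: Noyori-type asymmetric hydrogenation of an α,β-unsaturated acid, in which the carboxylate-bound Ru/(S)-H8-BINAP catalyst adds H2 to one alkene face and sets the (S) centre.

Step 2
Reactants: 2 (S)-2-methylbutanoic acid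
Product: 3 (S)-2-methylbutanoyl chloride
Conditions: (COCl)2, DMF (cat.), CH2Cl2, 0 to 20 °C
Reagents that add atoms: oxalyl chloride O=C(Cl)C(=O)Cl
Why: Acid chloride formation via the Vilsmeier-type intermediate without amine base, so the α-centre is not racemised.

Step 3
Reactants: 4 ethyl but-2-ynoate
Product: 5 ethyl (E)-3-methylpent-2-enoate
Conditions: Et2CuLi (1.1 equiv), THF, −78 °C; MeOH quench at −78 °C
Reagents that add atoms: lithium diethylcuprate [Li+].CC[Cu-]CC
Why: syn-Carbocupration of the ynoate with cold protonation places ethyl cis to H and methyl cis to the ester, giving the (E) enoate.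

Step 4
Reactants: 5 ethyl (E)-3-methylpent-2-enoate
Product: 6 (E)-3-methylpent-2-enoic acid
Conditions: LiOH, THF/MeOH/H2O, 20 °C; then 1 M HCl
Reagents that add atoms: lithium hydroxide [Li+].[OH-]
Why: Saponification of the ester with retention of the alkene geometry.

Step 5
Reactants: 7 2-methylprop-2-en-1-ol
Product: 8 (R)-2-methylglycidol
Conditions: Ti(OiPr)4 (5 mol%), D-(−)-diisopropyl tartrate (6 mol%), tBuOOH, 4 Å molecular sieves, CH2Cl2, −20 °C
Reagents that add atoms: tert-butyl hydroperoxide CC(C)(C)OO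
Why: Katsuki–Sharpless asymmetric epoxidation sets the first stereocentre (future C13) by catalyst control, the D-(−)-tartrate giving the (R)-epoxy alcohol.

Step 6
Reactants: 8 (R)-2-methylglycidol
Product: 9 (S)-2-methylpent-4-ene-1,2-diol
Conditions: vinylMgBr (2.5 equiv), CuI (10 mol%), THF, −30 to 0 °C; aq. NH4Cl
Reagents that add atoms: vinylmagnesium bromide C=C[Mg]Br
Why: Copper-catalysed Grignard opening of the epoxide at the unsubstituted CH2 leaves the quaternary carbinol centre untouched.

Step 7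
Reactants: 9 (S)-2-methylpent-4-ene-1,2-diol
Product: 10 (4S)-2,2,4-trimethyl-4-(prop-2-en-1-yl)-1,3-dioxolane
Conditions: 2,2-dimethoxypropane, PPTS (cat.), CH2Cl2, 20 °C
Reagents that add atoms: 2,2-dimethoxypropane COC(C)(C)OC
Why: Acid-catalysed transketalisation protects the tertiary/primary diol as an acetonide for the whole middle of the route.

Step 8
Reactants: 10 (4S)-2,2,4-trimethyl-4-(prop-2-en-1-yl)-1,3-dioxolane
Product: 12 2-[(4S)-2,2,4-trimethyl-1,3-dioxolan-4-yl]acetaldehyde, via ozonide 11 (not isolated)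
Conditions: O3, CH2Cl2, −78 °C; then Me2S, −78 to 20 °C
Reagents that add atoms: ozone [O-][O+]=O
Why: Ozonolysis with reductive work-up cleaves the terminal alkene to the aldehyde without affecting the acetonide or the stereocentre.

Step 9
Reactants: 12 2-[(4S)-2,2,4-trimethyl-1,3-dioxolan-4-yl]acetaldehyde; 13 methyl vinyl ketone
Product: 14 (2R)-5-oxo-2-[(4S)-2,2,4-trimethyl-1,3-dioxolan-4-yl]hexanal
Conditions: (R)-2-[diphenyl(trimethylsilyloxy)methyl]pyrrolidine (10 mol%), ethyl 3,4-dihydroxybenzoate (20 mol%), 13 (1.5 equiv), neat, 4 °C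
Reagents that add atoms: none
Why: Enamine-catalysed Michael addition in which the (R)-diarylprolinol silyl ether shields one enamine face, setting the (2R) centre (future C7) under catalyst control.

Step 10
Reactants: 14 (2R)-5-oxo-2-[(4S)-2,2,4-trimethyl-1,3-dioxolan-4-yl]hexanal
Product: 15 (4S)-4-[(4S)-2,2,4-trimethyl-1,3-dioxolan-4-yl]cyclohex-2-en-1-one
Conditions: LiOH, iPrOH, 20 °C
Reagents that add atoms: none
Why: Intramolecular aldol condensation (Robinson-type closure) of the methyl ketone onto the aldehyde forms the cyclohexenone ring without eroding the γ-stereocentre.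

Step 11
Reactants: 15 (4S)-4-[(4S)-2,2,4-trimethyl-1,3-dioxolan-4-yl]cyclohex-2-en-1-one
Product: 16 (2R,3R,4S)-2,3-dihydroxy-4-[(4S)-2,2,4-trimethyl-1,3-dioxolan-4-yl]cyclohexan-1-one
Conditions: OsO4 (2.5 mol%), N-methylmorpholine N-oxide (1.5 equiv), acetone/H2O 8:1, 20 °C
Reagents that add atoms: N-methylmorpholine N-oxide C[N+]1([O-])CCOCC1; water O
Why: Upjohn syn-dihydroxylation of the enone occurs on the face anti to the bulky quaternary C7 substituent, setting C5 and C6 cis to each other and trans to that substituent.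

Step 12
Reactants: 16 (2R,3R,4S)-2,3-dihydroxy-4-[(4S)-2,2,4-trimethyl-1,3-dioxolan-4-yl]cyclohexan-1-one
Product: 17 bis-acetonide ketone (C4 ketone; C5/C6 cis-fused dioxolane)
Conditions: 2,2-dimethoxypropane, PPTS (cat.), acetone, 20 °C
Reagents that add atoms: 2,2-dimethoxypropane COC(C)(C)OC
Why: Transketalisation of the cis-diol locks C5/C6 as an acetonide and removes the free α-ketol.

Step 13
Reactants: 17 bis-acetonide ketone
Product: 19 bis-acetonide cyclohexenone (C4 ketone; C3a=C7a alkene), via silyl enol ether 18 (not isolated)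
Conditions: LiN(SiMe3)2, Me3SiCl (in situ quench), THF, −78 °C; then Pd(OAc)2 (1.05 equiv), MeCN, 20 °C
Reagents that add atoms: none
Why: Kinetic deprotonation at the unsubstituted α-CH2 (C3a) with in situ silylation, then Saegusa–Ito oxidation, places the enone on the C3a/C7a side without enolising toward the alkoxy-bearing C5.

Step 14
Reactants: 19 bis-acetonide cyclohexenone
Product: 20 C7a-allyl trimethylsilyl enol ether (C3a=C4–OSiMe3)
Conditions: allylMgBr (1.5 equiv), CuBr·SMe2 (20 mol%), Me3SiCl (2 equiv), THF, −78 °C; Et3N/pentane work-up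
Reagents that add atoms: allylmagnesium bromide C=CC[Mg]Br; chlorotrimethylsilane C[Si](C)(C)Cl
Why: Copper-catalysed, Me3SiCl-accelerated conjugate allylation adds at C7a anti to the adjacent quaternary C7 substituent (trans) and traps the enolate regiospecifically.

Step 15
Reactants: 20 C7a-allyl trimethylsilyl enol ether
Product: 22 all-trans keto ester (C3a–CH2CO2Me; C7a-allyl; C4 ketone), via lithium enolate 21 (not isolated)
Conditions: MeLi (1.05 equiv), THF, 0 °C; then BrCH2CO2Me (1.5 equiv), DMPU, −78 to −30 °C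
Reagents that add atoms: methyl bromoacetate COC(=O)CBr
Why: Regiospecific enolate generation by Si–O cleavage and alkylation at C3a trans to the C7a allyl group (and away from the axial C5 oxygen) gives the trans-2,3-disubstituted cyclohexanone.

Step 16
Reactants: 22 all-trans keto ester
Product: 23 C4-methylidene ester
Conditions: Cp2Ti(μ-Cl)(μ-CH2)AlMe2 (1.2 equiv), pyridine (cat.), THF/toluene, −40 to 0 °C
Reagents that add atoms: Tebbe reagent Cp2Ti(μ-Cl)(μ-CH2)AlMe2 C[Al-]1(C)C[Ti]([Cl+]1)(C1C=CC=C1)C1C=CC=C1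
Why: Tebbe methylenation converts the hindered, enolisable C4 ketone into the exocyclic methylene chemoselectively over the ester and without epimerising C3a or C5.

Step 17
Reactants: 23 C4-methylidene ester
Product: 24 C4-methylidene aldehyde (C3a–CH2CHO; C7a-allyl)
Conditions: iBu2AlH (1.1 equiv), CH2Cl2, −78 °C; aq. potassium sodium tartrate
Reagents that add atoms: none
Why: Partial reduction of the methyl ester stops at the aldehyde because the aluminium hemiacetal is stable at −78 °C.

Step 18
Reactants: 24 C4-methylidene aldehyde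
Product: 25 keto aldehyde (C3a–CH2CHO; C7a–CH2COCH3)
Conditions: PdCl2 (10 mol%), CuCl (1 equiv), O2 (1 atm), DMF/H2O 7:1, 20 °C
Reagents that add atoms: water O
Why: Tsuji–Wacker oxidation gives the methyl ketone from the monosubstituted allyl alkene, while the 1,1-disubstituted exocyclic alkene is inert.

Step 19
Reactants: 25 keto aldehyde
Product: 26 trans-fused 1-acetyl hydrindene (C1=C2 enone)
Conditions: KOH (2% aq.), MeOH, 0 to 20 °C
Reagents that add atoms: none
Why: Intramolecular aldol condensation (the 6-oxoheptanal to 1-acetylcyclopentene mode) joins the ketone α-carbon C1 to the aldehyde carbon C2, closing the five-membered ring on the pre-set trans C3a/C7a centres.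

Step 20
Reactants: 26 trans-fused 1-acetyl hydrindene
Product: 27 C1,C2-epoxy ketone
Conditions: H2O2 (30%), NaOH, MeOH, 0 °C
Reagents that add atoms: hydrogen peroxide OO
Why: Weitz–Scheffer nucleophilic epoxidation attacks only the enone, and the epoxide face is immaterial because C2 ends as a ketone.

Step 21
Reactants: 27 C1,C2-epoxy ketone
Product: 28 β-hydroxy ketone (C2–OH; C1-acetyl)
Conditions: SmI2 (2.5 equiv), THF/MeOH, −90 °C
Reagents that add atoms: none
Why: SmI2 reductive opening of the α,β-epoxy ketone cleaves the C1–O bond and gives the aldol-type β-hydroxy ketone without dehydration, C1 being drawn in its thermodynamic configuration (acetyl trans to the C7a–C7 bond).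

Step 22
Reactants: 28 β-hydroxy ketone
Product: 29 C2 tert-butyldimethylsilyl ether of 28
Conditions: tBuMe2SiOTf, 2,6-lutidine, CH2Cl2, −78 °C; then DBU (0.2 equiv), CH2Cl2, 20 °C
Reagents that add atoms: tert-butyldimethylsilyl trifluoromethanesulfonate CC(C)(C)[Si](C)(C)OS(=O)(=O)C(F)(F)F
Why: Silylation masks C2–O until the last step, and the DBU treatment equilibrates C1 (α to the ketone) to the epimer that avoids the C7 substituent.

Step 23
Reactants: 29 C2 tert-butyldimethylsilyl ether
Product: 30 (11R)-alcohol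
Conditions: ketoreductase (anti-Prelog, (R)-selective NADPH-dependent alcohol dehydrogenase of the Lactobacillus kefir type), NADP+ (cat.), iPrOH (10 vol%), potassium phosphate buffer pH 7.0, MgSO4 (1 mM), DMSO (10 vol%), 30 °C
Reagents that add atoms: none
Why: Ketoreductase-catalysed reduction of the methyl ketone delivers hydride to one carbonyl face under enzyme control and sets the (R)-carbinol at C11.

Step 24
Reactants: 30 (11R)-alcohol
Product: 31 (11R)-acetate
Conditions: Ac2O, pyridine, DMAP (cat.), CH2Cl2, 0 to 20 °C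
Reagents that add atoms: acetic anhydride CC(=O)OC(C)=O
Why: DMAP-catalysed acetylation of the only free hydroxyl installs the side-chain acetate.

Step 25
Reactants: 31 (11R)-acetate
Product: 32 tetraol (C5–OH; C6–OH; C13–OH; C14–OH)
Conditions: AcOH/H2O 4:1, 40 °C
Reagents that add atoms: none
Why: Mild acid hydrolysis removes both isopropylidene ketals while the secondary silyl ether and the acetate survive.

Step 26
Reactants: 32 tetraol
Product: 33 C14 primary tosylate
Conditions: TsCl (1.1 equiv), pyridine, CH2Cl2, 0 °C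
Reagents that add atoms: p-toluenesulfonyl chloride Cc1ccc(cc1)S(=O)(=O)Cl
Why: Sulfonylation is selective for the primary hydroxyl over the two secondary and the tertiary ones.

Step 27
Reactants: 33 C14 primary tosylate; 3 (S)-2-methylbutanoyl chloride
Product: 34 C6 (S)-2-methylbutanoate
Conditions: Me2SnCl2 (10 mol%), K2CO3, THF, 20 °C
Reagents that add atoms: none
Why: Tin-catalysed regioselective acylation of the cis-5,6-diol goes to the equatorial C6–OH, and the amine-free conditions keep the acyl α-centre intact.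

Step 28
Reactants: 34 C6 (S)-2-methylbutanoate; 6 (E)-3-methylpent-2-enoic acid
Product: 36 C5 (E)-3-methylpent-2-enoate of 34, via mixed anhydride 35 (not isolated)
Conditions: 6, 2,4,6-Cl3C6H2COCl, Et3N, toluene, 20 °C; then 34, DMAP, 40 °C
Reagents that add atoms: none
Why: Yamaguchi esterification acylates the hindered axial allylic C5–OH, the tertiary C13–OH being inert and the (E) geometry preserved.

Step 29
Reactants: 36 C5 (E)-3-methylpent-2-enoate
Product: 37 oxirane (C13–C14 epoxide; C2 silyl ether)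
Conditions: DBU (1.5 equiv), CH2Cl2, 20 °C
Reagents that add atoms: none
Why: Intramolecular Williamson etherification of the tertiary alcohol onto the primary tosylate closes the oxirane with retention at the quaternary centre set in step 5, and no free C6–OH is left to compete.

Step 30
Reactants: 37 oxirane
Product: 38 C2 alcohol
Conditions: HF·pyridine, pyridine, THF, 0 to 20 °C
Reagents that add atoms: none
Why: Buffered fluoride desilylation frees C2–OH without opening the epoxide or cleaving the esters.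

Step 31
Reactants: 38 C2 alcohol
Product: 39 target CNP0120390.2
Conditions: Dess–Martin periodinane, NaHCO3, CH2Cl2, 0 to 20 °C
Reagents that add atoms: none
Why: Buffered Dess–Martin oxidation gives the C2 ketone without β-elimination of the acetate, C1 already holding the thermodynamically preferred configuration.

**Compound list**
1 | tiglic acid, (E)-2-methylbut-2-enoic acid | C/C=C(\C)C(=O)O | starting material
2 | (S)-2-methylbutanoic acid | CC[C@H](C)C(=O)O | intermediate
3 | (S)-2-methylbutanoyl chloride | CC[C@H](C)C(=O)Cl | intermediate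
4 | ethyl but-2-ynoate | CC#CC(=O)OCC | starting material
5 | ethyl (E)-3-methylpent-2-enoate | CC/C(C)=C/C(=O)OCC | intermediate
6 | (E)-3-methylpent-2-enoic acid | CC/C(C)=C/C(=O)O | intermediate
7 | 2-methylprop-2-en-1-ol (methallyl alcohol) | C=C(C)CO | starting material
8 | (R)-2-methylglycidol, [(2R)-2-methyloxiran-2-yl]methanol | C[C@@]1(CO)CO1 | intermediate
9 | (S)-2-methylpent-4-ene-1,2-diol | C=CC[C@@](O)(C)CO | intermediate
10 | (4S)-2,2,4-trimethyl-4-(prop-2-en-1-yl)-1,3-dioxolane | C=CC[C@@]1(C)COC(C)(C)O1 | intermediate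
11 | ozonide (1,2,4-trioxolane) of 10 | C1OOC(C[C@@]2(C)COC(C)(C)O2)O1 | intermediate
12 | 2-[(4S)-2,2,4-trimethyl-1,3-dioxolan-4-yl]acetaldehyde | O=CC[C@@]1(C)COC(C)(C)O1 | intermediate
13 | methyl vinyl ketone (but-3-en-2-one) | CC(=O)C=C | starting material
14 | (2R)-5-oxo-2-[(4S)-2,2,4-trimethyl-1,3-dioxolan-4-yl]hexanal | O=C[C@@H]([C@@]1(C)COC(C)(C)O1)CCC(C)=O | intermediate
15 | (4S)-4-[(4S)-2,2,4-trimethyl-1,3-dioxolan-4-yl]cyclohex-2-en-1-one | O=C1C=C[C@@H]([C@@]2(C)COC(C)(C)O2)CC1 | intermediate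
16 | (2R,3R,4S)-2,3-dihydroxy-4-[(4S)-2,2,4-trimethyl-1,3-dioxolan-4-yl]cyclohexan-1-one | O=C1CC[C@H]([C@@]2(C)COC(C)(C)O2)[C@@H](O)[C@H]1O | intermediate
17 | bis-acetonide ketone: 2,3-O-isopropylidene derivative of 16 | O=C1CC[C@H]([C@@]2(C)COC(C)(C)O2)[C@H]3OC(C)(C)O[C@@H]13 | intermediate
18 | trimethylsilyl enol ether of 17 (C3a=C4) | C[Si](C)(C)OC1=CC[C@H]([C@@]2(C)COC(C)(C)O2)[C@H]3OC(C)(C)O[C@@H]13 | intermediate
19 | bis-acetonide cyclohexenone (C4 ketone, C3a=C7a alkene) | O=C1C=C[C@H]([C@@]2(C)COC(C)(C)O2)[C@H]3OC(C)(C)O[C@@H]13 | intermediate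
20 | C7a-allyl trimethylsilyl enol ether (allyl trans to the C7 dioxolane) | C[Si](C)(C)OC1=C[C@@H](CC=C)[C@H]([C@@]2(C)COC(C)(C)O2)[C@H]3OC(C)(C)O[C@@H]13 | intermediate
21 | lithium enolate from 20 | [Li]OC1=C[C@@H](CC=C)[C@H]([C@@]2(C)COC(C)(C)O2)[C@H]3OC(C)(C)O[C@@H]13 | intermediate
22 | all-trans keto ester (C3a–CH2CO2Me, C7a-allyl, C4 ketone) | O=C1[C@H](CC(=O)OC)[C@@H](CC=C)[C@H]([C@@]2(C)COC(C)(C)O2)[C@H]3OC(C)(C)O[C@@H]13 | intermediate
23 | C4-methylidene ester | C=C1[C@H](CC(=O)OC)[C@@H](CC=C)[C@H]([C@@]2(C)COC(C)(C)O2)[C@H]3OC(C)(C)O[C@@H]13 | intermediate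
24 | C4-methylidene aldehyde (C3a–CH2CHO, C7a-allyl) | C=C1[C@H](CC=O)[C@@H](CC=C)[C@H]([C@@]2(C)COC(C)(C)O2)[C@H]3OC(C)(C)O[C@@H]13 | intermediate
25 | keto aldehyde (C3a–CH2CHO, C7a–CH2COCH3) | C=C1[C@H](CC=O)[C@@H](CC(C)=O)[C@H]([C@@]2(C)COC(C)(C)O2)[C@H]3OC(C)(C)O[C@@H]13 | intermediate
26 | trans-fused 1-acetyl hydrindene (C1=C2 enone), bis-acetonide | C=C1[C@@H]2CC=C(C(C)=O)[C@H]2[C@H]([C@@]3(C)COC(C)(C)O3)[C@H]4OC(C)(C)O[C@@H]14 | intermediate
27 | C1,C2-epoxy ketone (epoxide face unassigned) | C=C1[C@@H]2CC3OC3(C(C)=O)[C@H]2[C@H]([C@@]4(C)COC(C)(C)O4)[C@H]5OC(C)(C)O[C@@H]15 | intermediate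
28 | β-hydroxy ketone (C2–OH unassigned, C1-acetyl as in the target) | C=C1[C@@H]2CC(O)[C@H](C(C)=O)[C@H]2[C@H]([C@@]3(C)COC(C)(C)O3)[C@H]4OC(C)(C)O[C@@H]14 | intermediate
29 | C2 tert-butyldimethylsilyl ether of 28 | C=C1[C@@H]2CC(O[Si](C)(C)C(C)(C)C)[C@H](C(C)=O)[C@H]2[C@H]([C@@]3(C)COC(C)(C)O3)[C@H]4OC(C)(C)O[C@@H]14 | intermediate
30 | (11R)-alcohol | C=C1[C@@H]2CC(O[Si](C)(C)C(C)(C)C)[C@H]([C@@H](C)O)[C@H]2[C@H]([C@@]3(C)COC(C)(C)O3)[C@H]4OC(C)(C)O[C@@H]14 | intermediate
31 | (11R)-acetate | C=C1[C@@H]2CC(O[Si](C)(C)C(C)(C)C)[C@H]([C@@H](C)OC(C)=O)[C@H]2[C@H]([C@@]3(C)COC(C)(C)O3)[C@H]4OC(C)(C)O[C@@H]14 | intermediate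
32 | tetraol (C5, C6, C13, C14 hydroxyls free) | C=C1[C@@H]2CC(O[Si](C)(C)C(C)(C)C)[C@H]([C@@H](C)OC(C)=O)[C@H]2[C@H]([C@@](O)(C)CO)[C@@H](O)[C@H]1O | intermediate
33 | C14 primary tosylate | C=C1[C@@H]2CC(O[Si](C)(C)C(C)(C)C)[C@H]([C@@H](C)OC(C)=O)[C@H]2[C@H]([C@@](O)(C)COS(=O)(=O)c3ccc(C)cc3)[C@@H](O)[C@H]1O | intermediate
34 | C6 (S)-2-methylbutanoate of 33 | C=C1[C@@H]2CC(O[Si](C)(C)C(C)(C)C)[C@H]([C@@H](C)OC(C)=O)[C@H]2[C@H]([C@@](O)(C)COS(=O)(=O)c3ccc(C)cc3)[C@@H](OC(=O)[C@@H](C)CC)[C@H]1O | intermediate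
35 | mixed anhydride of 6 with 2,4,6-trichlorobenzoic acid | CC/C(C)=C/C(=O)OC(=O)c1c(Cl)cc(Cl)cc1Cl | intermediate
36 | C5 (E)-3-methylpent-2-enoate, C6 (S)-2-methylbutanoate, C14 tosylate | C=C1[C@@H]2CC(O[Si](C)(C)C(C)(C)C)[C@H]([C@@H](C)OC(C)=O)[C@H]2[C@H]([C@@](O)(C)COS(=O)(=O)c3ccc(C)cc3)[C@@H](OC(=O)[C@@H](C)CC)[C@H]1OC(=O)/C=C(\C)CC | intermediate
37 | oxirane with C2 silyl ether | C=C1[C@@H]2CC(O[Si](C)(C)C(C)(C)C)[C@H]([C@@H](C)OC(C)=O)[C@H]2[C@H]([C@@]3(C)CO3)[C@@H](OC(=O)[C@@H](C)CC)[C@H]1OC(=O)/C=C(\C)CC | intermediate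
38 | C2 alcohol | C=C1[C@@H]2CC(O)[C@H]([C@@H](C)OC(C)=O)[C@H]2[C@H]([C@@]3(C)CO3)[C@@H](OC(=O)[C@@H](C)CC)[C@H]1OC(=O)/C=C(\C)CC | intermediate
39 | CNP0120390.2: (1S,3aR,5S,6R,7S,7aR)-1-[(1R)-1-acetoxyethyl]-4-methylidene-6-{[(2S)-2-methylbutanoyl]oxy}-7-[(2S)-2-methyloxiran-2-yl]-2-oxooctahydro-1H-inden-5-yl (2E)-3-methylpent-2-enoate | C=C1[C@@H]2CC(=O)[C@H]([C@@H](C)OC(C)=O)[C@H]2[C@H]([C@@]2(C)CO2)[C@@H](OC(=O)[C@@H](C)CC)[C@H]1OC(=O)/C=C(\C)CC | target

**Step count and risks**
Total step count: 31. Longest linear sequence: 27 steps (steps 5–31, from 7 to 39).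

Step 9 (amine-catalysed Michael addition). The aldehyde 12 is β-quaternary and β-oxygenated, so enamine formation and attack on 13 may be slow, and β-alkoxide loss is possible. The fallback sets out from 12 and comes back at 14. Compound 12 is condensed with (S)-1-amino-2-(methoxymethyl)pyrrolidine to the SAMP hydrazone F1. Deprotonation with LiN(iPr)2 and alkylation with 4-iodo-2-methylbut-1-ene (Enders alkylation, auxiliary control) gives the alkylated hydrazone F2. Ozonolysis (O3, then Me2S) cleaves both the C=N and the C=C bond and gives 14.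

Step 23 (ketoreductase reduction). The bulky bicyclic methyl ketone 29 may be accepted poorly even after enzyme screening. The fallback sets out from 29 and comes back at 31, so step 24 falls away. NaBH4 in MeOH reduces 29 to the C11-epimeric alcohol mixture F3. An immobilised lipase (Candida antarctica lipase B) with vinyl acetate in tBuOMe at 40 °C acetylates only the (R)-carbinol (Kazlauskas rule) and gives 31 directly. The unreacted (11S)-alcohol F4 is separated and oxidised back to 29 with Dess–Martin periodinane for recycling.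

Step 27 (regioselective C6 acylation). Selectivity between the equatorial C6–OH and the axial allylic C5–OH, or acyl migration between them, may be insufficient. The fallback sets out from 33 and comes back at 36, replacing steps 27 and 28 by a protecting-group relay with the ester order reversed. Et3SiCl and imidazole at −30 °C silylate the less hindered equatorial hydroxyl to give the C6 triethylsilyl ether F5. Yamaguchi esterification with 6 gives the C5 enoate silyl ether F6. PPTS in MeOH at 0 °C removes the triethylsilyl group (no epoxide is present yet) to give the C6 alcohol F7. Acylation of F7 with 3 (pyridine, DMAP, 0 °C) gives 36.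

**Further compounds**
F1 | step 9 | SAMP hydrazone of 12 | COC[C@@H]1CCCN1/N=C/C[C@@]2(C)COC(C)(C)O2
F2 | step 9 | alkylated SAMP hydrazone (3-methylbut-3-enyl group at the α-carbon) | COC[C@@H]1CCCN1/N=C/[C@@H]([C@@]2(C)COC(C)(C)O2)CCC(C)=C
F3 | step 23 | C11-epimeric alcohol mixture from 29 | C=C1[C@@H]2CC(O[Si](C)(C)C(C)(C)C)[C@H](C(C)O)[C@H]2[C@H]([C@@]3(C)COC(C)(C)O3)[C@H]4OC(C)(C)O[C@@H]14
F4 | step 23 | (11S)-alcohol | C=C1[C@@H]2CC(O[Si](C)(C)C(C)(C)C)[C@H]([C@H](C)O)[C@H]2[C@H]([C@@]3(C)COC(C)(C)O3)[C@H]4OC(C)(C)O[C@@H]14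
F5 | step 27 | C6 triethylsilyl ether of 33 | C=C1[C@@H]2CC(O[Si](C)(C)C(C)(C)C)[C@H]([C@@H](C)OC(C)=O)[C@H]2[C@H]([C@@](O)(C)COS(=O)(=O)c3ccc(C)cc3)[C@@H](O[Si](CC)(CC)CC)[C@H]1O
F6 | step 27 | C5 (E)-3-methylpent-2-enoate C6 triethylsilyl ether | C=C1[C@@H]2CC(O[Si](C)(C)C(C)(C)C)[C@H]([C@@H](C)OC(C)=O)[C@H]2[C@H]([C@@](O)(C)COS(=O)(=O)c3ccc(C)cc3)[C@@H](O[Si](CC)(CC)CC)[C@H]1OC(=O)/C=C(\C)CC
F7 | step 27 | C5 (E)-3-methylpent-2-enoate C6 alcohol | C=C1[C@@H]2CC(O[Si](C)(C)C(C)(C)C)[C@H]([C@@H](C)OC(C)=O)[C@H]2[C@H]([C@@](O)(C)COS(=O)(=O)c3ccc(C)cc3)[C@@H](O)[C@H]1OC(=O)/C=C(\C)CC
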